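Remark on the chemistry: ring atoms are numbered as in quinic acid (C1 carries O1 and the carboxyl carbon C7; C3, C4 and C5 carry O3, O4 and O5). BDA stands for the butane-2,3-diacetal, the (2S,3S)-2,3-dimethoxybutane-2,3-diyl group bridging O4 and O5. The acid chlorides 11 and 15 are assumed to be used without purification.

## Analysis of the target

The target is a single cyclohexane ring. It carries a tertiary carbinol with the carboxyl group (C1, C7), two methylenes (C2, C6) and three contiguous secondary carbinols (C3, C4, C5). O3 bears an (E)-caffeate and O4 an (E)-p-coumarate, while O1–H, O5–H and the acid are free. The stereodescriptors place O1, O3 and O4 on one face and O5 with C7 on the other, which is the pattern of (−)-quinic acid. The two esters therefore sit on the cis-diol, and the free O5–H is trans to O4. The sensitive groups are the catechol (oxidation, above all in base), the two conjugated esters, and the O4-ester/O5-hydroxyl pair, across which an acyl group shifts as soon as the medium turns basic. The difficulty is not the skeleton. It lies in securing four ring stereocentres as one enantiomer, the fully substituted C1 included, in placing two different acyl groups on two neighbouring hydroxyls out of four, and in unmasking phenols and acid without base. The strategy rests on the fact that C3, C4 and C5 with their oxygens are exactly those of shikimic acid 1. Its ring lacks only an oxygen on C1 and a hydrogen on C2, and its allylic O3–H lies on the face where O1 has to arrive. A second useful feature is that O5 and C7 are cis. The C7–O5 lactone can therefore mask acid and O5 at once, and it flips the chair so that O3–H becomes equatorial and O4–H axial.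

## Retrosynthetic reasoning

**17 ⇒ 16.** The last operation must free three phenols, the acid and O5–H together and without base, because in 17 the O4 ester neighbours the free O5–H. The bonds cut last are therefore the three aryl O–acetyl bonds and the C7–O5 lactone bond, all by acid hydrolysis. The lactone of 16 keeps O5 and the carboxyl silent until then.

**16 ⇒ 12 + 15.** The O4–acyl bond is cut next. In 12, O3 is already esterified and O5 is in the lactone, so the axial O4–H competes only with the tertiary O1–H. The forward step is a catalysed acylation with the acetylated p-coumaroyl chloride 15.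

**12 ⇒ 8 + 11.** The O3–acyl bond is cut in this order because the lactone bridge of 8 holds the chair in which O3–H is equatorial and O4–H axial. The first equivalent of an acylating agent should therefore choose O3. The forward step has to be a kinetically controlled mono-acylation with 11.

**11 ⇒ 10 ⇒ 9 and 15 ⇒ 14 ⇒ 13.** The acyl C–Cl bonds go back to the acids 10 and 14, and the aryl acetates to the phenols of 9 and 13. Acetates are chosen because the final acid treatment removes them together with the lactone, so they cost no separate step.

**8 ⇒ 7 ⇒ 6.** Cutting C7–O5 gives 7, the natural acid itself. Lactonisation can reach only O5, the one hydroxyl cis to C7. Compound 7 is the hydrolysis product of 6, whose acetal and ester fall together.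

**6 ⇒ 5 ⇒ 4.** The C2–H bond of 6 is traced to the C2–I bond of 5 (radical dehalogenation), and C2–I together with O1–H to the oxirane of 4. The oxygen on C2 is removed in these two steps because an α,β-epoxy ester must here be opened at the β-carbon. Electron-transfer reductants would break C1–O instead and erase the centre just made. The forward opening must put the nucleophile on C2 only. C1 is fully substituted, and the locked chair demands trans-diaxial opening, which is opening at C2.

**4 ⇒ 3 (key disconnection).** Both C–O bonds of the oxirane are cut, revealing the C1=C2 alkene of a shikimate ester. This is the only change that separates a quinate from a shikimate. What is gained is that C3, C4 and C5 come with the starting material and C1 is set from C3. The forward reaction must deliver oxygen to the alkene face cis to O3–H, against the steric preference for the other face, and must cope with an alkene deactivated by the ester.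

**3 ⇒ 2 ⇒ 1.** Removing the acetal across the trans-diequatorial O4/O5 diol and the methyl ester leads to 1. The acetal has four functions:
- it removes O5–H, a possible director for the wrong face and an internal nucleophile towards C2 of the epoxide;
- it leaves O3–H as the only hydroxyl;
- it locks the chair for the later epoxide opening;
- it keeps every intermediate up to 6 soluble in non-polar solvents.

## Alternatives that were turned down

**Alternative 1:** The disconnection is the carbocycle itself, at C1–C6 and C2–C3, into buta-1,3-diene A2 and 2-(benzoyloxy)acrolein A3. The forward key step is a Diels–Alder reaction of A2 with A3 under iminium activation by a chiral primary ammonium salt. It gives (1-formylcyclohex-3-en-1-yl) benzoate A1 with C1 set by the catalyst. That centre would then be relayed to C3, C4 and C5 after oxidation of the aldehyde, by halolactonisation onto the ring alkene (which makes the C7–O5 bridge), elimination and dihydroxylation anti to the bridge.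
- For it: the ring and the hardest centre come from one catalytic step on achiral bulk chemicals, and either enantiomer is accessible. O1 arrives benzoylated, so the tertiary hydroxyl cannot compete in the later acylations. On this point it is stronger than the chosen route, which relies on the low reactivity of O1–H.
- Against it: only one of four stereocentres comes from the key step, and its enantiopurity depends on a catalyst acting on an unsubstituted, gaseous, weakly reactive diene. The other three hang on consecutive diastereoselective steps, an osmium-based dihydroxylation among them. The O1 benzoate would finally have to leave under conditions that spare two cinnamates.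
- Comparison: the step counts to the lactone stage are close. The chosen route offers instead three centres of secured absolute configuration bought with 1, a single stereochemical question (one face of one alkene) and no dependence on an enantiomeric excess.

**Alternative 2:** The disconnection cuts C1–O and C4–O together, from a bicyclic endoperoxide. The forward key step is the [4+2] addition of singlet oxygen (O2, light, a porphyrin sensitiser) across C1 and C4 of methyl 5-(tert-butyldimethylsilyloxy)cyclohexa-1,3-diene-1-carboxylate A5, anti to the silyloxy group. It gives the 2,3-dioxabicyclo[2.2.2]octene A4.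
- For it: two C–O bonds, the tertiary one included, form in one step with O1 and O4 necessarily cis, as the target requires. The reagent is also less troubled by the electron-poor ester-bearing alkene than a peracid is, which is an advantage over the chosen key step.
- Against it: A5 can be reached from 1 only by deleting O3, an oxygen the target needs. After O–O cleavage the C2=C3 alkene must be hydrated with oxygen on C3 cis to O4 and hydrogen on C2. That is a regio- and stereochemical problem of the same kind as the one the chosen key step solves, now added on top. A5 is one elimination away from a benzoate, and A4 is a peroxide.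
- Comparison: more steps, with O3 removed and re-made. The chosen route never touches C3 to C5.

**Alternative 3:** The disconnection is the C3–C4 bond of the lactone, quinide A7 (the same compound as 8), back to the lactone dialdehyde A6. The forward key step is a pinacol coupling of the two aldehydes of A6 with SmI2 (divalent samarium). It closes the six-membered ring and forms the cis-diol through a samarium-bridged diketyl.
- For it: the ring and both secondary carbinols form in one step, directly at the lactone 8 on which the end game is built. In convergence on that intermediate it is equal to the chosen route.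
- Against it: A6 already contains C1 and C5, so the stereochemical work is only moved into a separate asymmetric synthesis of a densely functionalised lactone. The C4 aldehyde is α to the epimerisable C5. The ketyl at C4 is α to the C5–O(acyl) bond, a unit that divalent samarium tends to cleave reductively, which would destroy the lactone. Only the cis-diol anti to the bridge is wanted.
- Comparison: the chosen route reaches 8 in five steps from 1 with every centre under substrate control. This alternative needs a longer synthesis of A6 to run one step.

Key step: step 2

## Route

Step 1
Reactants: 1 shikimic acid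
Product: 3 methyl 4,5-O-[(2S,3S)-2,3-dimethoxybutane-2,3-diyl]shikimate (BDA acetal across O4/O5; allylic O3–H free), via methyl shikimate 2 (not isolated)
Conditions: 2,2,3,3-tetramethoxybutane, HC(OMe)3, CSA (cat.), MeOH, reflux
Reagents that add atoms: methanol, CO; 2,2,3,3-tetramethoxybutane, COC(C)(OC)C(C)(OC)OC
Why: Fischer esterification followed in the same pot by thermodynamic trans-acetalisation; only the trans-diequatorial O4/O5 diol can form the trans-fused dioxane with both methoxy groups axial (double anomeric stabilisation), so the cis-related O3–H stays free. No ring stereocentre is touched, and the two acetal centres are set under thermodynamic control by the chirality of the diol.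

Step 2
Reactants: 3 methyl 4,5-O-BDA-shikimate
Product: 4 methyl 1,2-epoxy-4,5-O-BDA-shikimate (1,2-epoxide of 3 with the oxirane oxygen cis to O3–H)
Conditions: CF3CO3H [from (CF3CO)2O and urea·H2O2], Na2HPO4, CH2Cl2, 0 °C → rt
Reagents that add atoms: trifluoroperacetic acid, OOC(=O)C(F)(F)F
Why: Henbest-type hydroxyl-directed epoxidation, run with the peracid strong enough for a conjugated ester: the allylic O3–H hydrogen-bonds to the peracid, so the electrophilic oxygen is handed to the C1=C2 face that carries O3 in one concerted, spiro (butterfly) transition state in which C1–O and C2–O form together while O–O breaks. The closest known reaction type is the cis-selective peracid epoxidation of cyclohex-2-en-1-ols, combined with the known epoxidation of α,β-unsaturated esters by CF3CO3H where weaker peracids are sluggish. The oxirane closes by this single syn oxygen-atom transfer (a [2+1] addition to the alkene), not by a stepwise ring closure, so the two new C–O bonds are necessarily cis to each other. Both new stereocentres, C1 and C2, are fixed by the face of attack, and that face is controlled by the C3 stereocentre through its hydroxyl. The selectivity needed is facial only, since there is one alkene. The BDA acetal secures it by removing O5–H, the one donor that could guide the reagent to the wrong face, so that O3–H is the only hydrogen-bond donor, and by keeping the substrate soluble in CH2Cl2, where the directing hydrogen bond is not disturbed by the solvent. Na2HPO4 takes up CF3CO2H so that neither the acetal nor the glycidic ester is opened.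

Step 3
Reactants: 4 methyl 1,2-epoxy-4,5-O-BDA-shikimate
Product: 5 methyl 2-iodo-4,5-O-BDA-quinate (iodohydrin: iodine on C2 trans to O1 and O3; O1–H cis to O3–H)
Conditions: MgI2, Et2O/toluene, −40 → 0 °C; aq. Na2S2O3 work-up
Reagents that add atoms: magnesium iodide, [Mg+2].[I-].[I-]
Why: Lewis-acid-assisted SN2 opening of a glycidic ester by iodide; C1 is fully substituted and α to the ester, so neither displacement nor ionisation can occur there, and in the chair locked by the trans-fused BDA ring only attack at C2 from the face opposite the oxirane gives the trans-diaxial product (Fürst–Plattner rule). C2 is inverted and C1 keeps its oxygen, so O1–H remains cis to O3–H.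

Step 4
Reactants: 5 methyl 2-iodo-4,5-O-BDA-quinate
Product: 6 methyl 4,5-O-[(2S,3S)-2,3-dimethoxybutane-2,3-diyl]quinate (O1–H and O3–H free)
Conditions: Bu3SnH, AIBN (cat.), toluene, 80 °C
Reagents that add atoms: none
Why: Radical chain dehalogenation; the secondary C2 radical takes hydrogen from Bu3SnH, and neither neighbouring hydroxyl can leave as a radical, so no alkene forms. The C2 stereocentre disappears, and C1, C3, C4 and C5 are untouched.

Step 5
Reactants: 6 methyl 4,5-O-BDA-quinate
Product: 8 quinide (quinic acid 1,5-lactone; 1,3,4-trihydroxy-6-oxabicyclo[3.2.1]octan-7-one), via quinic acid 7 (not isolated)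
Conditions: 2 M aq. HCl, 70 °C; evaporate; then TsOH·H2O (cat.), toluene/DMF, reflux, Dean–Stark
Reagents that add atoms: water, O
Why: Aqueous acid hydrolyses the bis-acetal and the methyl ester, and butane-2,3-dione and methanol leave on evaporation. Azeotropic dehydration then closes the γ-lactone (acid-catalysed lactonisation) between C7 and O5, the only hydroxyl cis to the carboxyl, without touching a stereocentre.

Step 6
Reactants: 9 caffeic acid
Product: 10 (E)-3,4-diacetoxycinnamic acid (3,4-di-O-acetylcaffeic acid)
Conditions: Ac2O, pyridine, rt; cold dilute HCl work-up
Reagents that add atoms: acetic anhydride, CC(=O)OC(C)=O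
Why: O-Acetylation of both phenols, which protects the catechol against oxidation and against self-acylation later. The free acid is recovered after the acidic aqueous work-up and the E-alkene is not affected.

Step 7
Reactants: 10 (E)-3,4-diacetoxycinnamic acid
Product: 11 (E)-3,4-diacetoxycinnamoyl chloride
Conditions: (COCl)2, DMF (cat.), CH2Cl2, 0 °C → rt
Reagents that add atoms: oxalyl chloride, O=C(Cl)C(Cl)=O
Why: Acid chloride formation through the catalytic chloroiminium species; aryl acetates and the enoate are inert.

Step 8
Reactants: 8 quinide; 11 (E)-3,4-diacetoxycinnamoyl chloride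
Product: 12 3-O-(3,4-di-O-acetylcaffeoyl)quinide (O4–H and O1–H free)
Conditions: pyridine, CH2Cl2, −40 → −10 °C (11 added slowly, 1 equiv, no DMAP)
Reagents that add atoms: none
Why: Kinetically controlled O-acylation; in the lactone chair O3–H is the only equatorial secondary hydroxyl, O4–H is axial with syn-axial hydrogens on C2 and C6, and O1–H is tertiary and α to the lactone carbonyl. One equivalent at low temperature should therefore go to O3, as in the equatorial-selective acylation of cis-diols in pyranosides. No stereocentre is affected.

Step 9
Reactants: 13 p-coumaric acid
Product: 14 (E)-4-acetoxycinnamic acid (4-O-acetyl-p-coumaric acid)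
Conditions: Ac2O, pyridine, rt; cold dilute HCl work-up
Reagents that add atoms: acetic anhydride, CC(=O)OC(C)=O
Why: O-Acetylation of the phenol, as in step 6.

Step 10
Reactants: 14 (E)-4-acetoxycinnamic acid
Product: 15 (E)-4-acetoxycinnamoyl chloride
Conditions: (COCl)2, DMF (cat.), CH2Cl2, 0 °C → rt
Reagents that add atoms: oxalyl chloride, O=C(Cl)C(Cl)=O
Why: Acid chloride formation, as in step 7.

Step 11
Reactants: 12 3-O-(3,4-di-O-acetylcaffeoyl)quinide; 15 (E)-4-acetoxycinnamoyl chloride
Product: 16 3-O-(3,4-di-O-acetylcaffeoyl)-4-O-(4-O-acetyl-p-coumaroyl)quinide
Conditions: pyridine, DMAP (cat.), CH2Cl2, 0 °C → rt (15 in slight excess)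
Reagents that add atoms: none
Why: DMAP-catalysed acylation of the one remaining secondary hydroxyl; the tertiary O1–H reacts far more slowly and O5 is held in the lactone. Acylation by the acid chloride should outrun any base-mediated shift of the O3 ester to O4.

Step 12
Reactants: 16 3-O-(3,4-di-O-acetylcaffeoyl)-4-O-(4-O-acetyl-p-coumaroyl)quinide
Product: 17 3-O-[(E)-caffeoyl]-4-O-[(E)-p-coumaroyl]quinic acid (target)
Conditions: 2 M aq. HCl/THF, rt; acidic work-up and acidic reverse-phase purification, no base
Reagents that add atoms: water, O
Why: Acid-catalysed hydrolysis; the three phenyl acetates are cleaved far faster than the two alkyl cinnamates (better leaving group, no conjugative stabilisation), and the strained bicyclic lactone opens in water by acyl–oxygen cleavage, so C5 keeps its configuration. The acidic medium suppresses the base-catalysed O4→O5 acyl shift and oxidation of the catechol.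

## Compound list

1 | shikimic acid, (3R,4S,5R)-3,4,5-trihydroxycyclohex-1-ene-1-carboxylic acid | OC(=O)C1=C[C@@H](O)[C@@H](O)[C@H](O)C1 | starting material
2 | methyl shikimate | COC(=O)C1=C[C@@H](O)[C@@H](O)[C@H](O)C1 | intermediate (formed in the flask, not isolated)
3 | methyl 4,5-O-[(2S,3S)-2,3-dimethoxybutane-2,3-diyl]shikimate, O3–H free | COC(=O)C1=C[C@@H](O)[C@H]2O[C@](C)(OC)[C@@](C)(OC)O[C@@H]2C1 | intermediate
4 | methyl 1,2-epoxy-4,5-O-BDA-shikimate, oxirane cis to O3–H | COC(=O)[C@]12O[C@H]1[C@@H](O)[C@H]3O[C@](C)(OC)[C@@](C)(OC)O[C@@H]3C2 | intermediate
5 | methyl 2-iodo-4,5-O-BDA-quinate, iodine on C2 trans to O1 and O3 | COC(=O)[C@]1(O)[C@H](I)[C@@H](O)[C@H]2O[C@](C)(OC)[C@@](C)(OC)O[C@@H]2C1 | intermediate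
6 | methyl 4,5-O-[(2S,3S)-2,3-dimethoxybutane-2,3-diyl]quinate | COC(=O)[C@]1(O)C[C@@H](O)[C@H]2O[C@](C)(OC)[C@@](C)(OC)O[C@@H]2C1 | intermediate
7 | (−)-quinic acid, (1S,3R,4S,5R)-1,3,4,5-tetrahydroxycyclohexane-1-carboxylic acid | OC(=O)[C@]1(O)C[C@@H](O)[C@@H](O)[C@H](O)C1 | intermediate (formed in the flask, not isolated)
8 | quinide, quinic acid 1,5-lactone (O3–H equatorial, O4–H axial) | O[C@@]12C[C@@H](O)[C@@H](O)[C@@H](C1)OC2=O | intermediate
9 | caffeic acid | OC(=O)/C=C/c1ccc(O)c(O)c1 | starting material
10 | (E)-3,4-diacetoxycinnamic acid | CC(=O)Oc1ccc(/C=C/C(=O)O)cc1OC(C)=O | intermediate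
11 | (E)-3,4-diacetoxycinnamoyl chloride | CC(=O)Oc1ccc(/C=C/C(Cl)=O)cc1OC(C)=O | intermediate
12 | 3-O-(3,4-di-O-acetylcaffeoyl)quinide | O[C@@]12C[C@@H](OC(=O)/C=C/c3ccc(OC(C)=O)c(OC(C)=O)c3)[C@@H](O)[C@@H](C1)OC2=O | intermediate
13 | p-coumaric acid | OC(=O)/C=C/c1ccc(O)cc1 | starting material
14 | (E)-4-acetoxycinnamic acid | CC(=O)Oc1ccc(/C=C/C(=O)O)cc1 | intermediate
15 | (E)-4-acetoxycinnamoyl chloride | CC(=O)Oc1ccc(/C=C/C(Cl)=O)cc1 | intermediate
16 | 3-O-(3,4-di-O-acetylcaffeoyl)-4-O-(4-O-acetyl-p-coumaroyl)quinide | O[C@@]12C[C@@H](OC(=O)/C=C/c3ccc(OC(C)=O)c(OC(C)=O)c3)[C@@H](OC(=O)/C=C/c3ccc(OC(C)=O)cc3)[C@@H](C1)OC2=O | intermediate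
17 | 3-O-[(E)-caffeoyl]-4-O-[(E)-p-coumaroyl]quinic acid (CNP0077575.1) | O=C(/C=C/c1ccc(O)cc1)O[C@H]1[C@H](O)C[C@](O)(C(=O)O)C[C@H]1OC(=O)/C=C/c1ccc(O)c(O)c1 | target

## Step count and least certain steps

Total: 12 steps. Longest linear sequence: 8 steps from 1 (steps 1, 2, 3, 4, 5, 8, 11, 12).

**Step 2 (key step).** The most likely failure is slow conversion, because the alkene is conjugated to the ester. Prolonged exposure would then bring loss of facial control (the pseudoaxial O3–H is a weaker director than a pseudoequatorial one) or acid-mediated opening of the oxirane or the acetal. The fallback removes the deactivating conjugation first. It sets out from 3, where i-Bu2AlH in CH2Cl2 at −78 °C should reduce the ester to the allylic diol F1. Its now electron-rich trisubstituted alkene should be epoxidised by mCPBA (or tBuOOH with catalytic VO(acac)2) under direction of the ring hydroxyl to give the epoxy diol F2. LiAlH4 in THF should open F2 at C2 (less substituted carbon, trans-diaxial) to give the triol F3. Oxidation of the primary alcohol alone (TEMPO cat., NaOCl, NaClO2, buffered MeCN/water) should give the acetal acid F4. Aqueous HCl as in step 5 then converts F4 into 7, where the route is rejoined.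

**Step 3.** Iodide delivery to C2 is slowed by the oxygen on C3, and the Lewis acid may degrade the acetal or simply return 4. Attack at C1 is not expected. The fallback uses a soft anionic nucleophile without Lewis acid. It sets out from 4: PhSeNa, pre-formed from PhSeSePh and NaBH4 in EtOH, should open the oxirane at C2 to give the 2-phenylselanyl alcohol F5. Bu3SnH/AIBN then removes selenium and returns to the route at 6.

**Step 8.** The discrimination between equatorial O3–H and axial O4–H may be incomplete, leading to acylation at the wrong oxygen or at both, with products that are hard to separate. The fallback is a silyl relay that reverses the order of acylation. It sets out from 8: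
- TBSCl/imidazole in DMF should silylate the equatorial hydroxyl to give 3-O-TBS-quinide F6.
- 15 with pyridine/DMAP should acylate O4 to give the silylated mono-ester F7.
- HF·pyridine in THF should remove the silyl group to give 4-O-(4-acetoxycinnamoyl)quinide F8.
- 11 with pyridine at low temperature should acylate the freed equatorial O3–H.

The route is rejoined at 16, so that 12 and step 11 are bypassed. The weak point of the relay is a possible shift of the O4 ester to the freed O3–H before the last acylation.

**Step 12.** Hydrolysis of three aryl acetates in dilute acid is slow. During the long exposure the cinnamates may begin to hydrolyse, the lactone may open incompletely, or the O4 ester may shift to O5 once the lactone has opened. The fallback separates the two unmaskings. It sets out from 16: hydrazine acetate (N2H4·AcOH) in DMF at 0 °C should remove only the aryl acetates and give 3-O-caffeoyl-4-O-p-coumaroylquinide F9. A short treatment of F9 with dilute aqueous HCl in THF, which now has only the lactone to open, should give 17.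

## Further compounds

F1 | step 2 | 1-(hydroxymethyl)-4,5-O-BDA-cyclohex-1-ene-3,4,5-triol, the C7 alcohol of 3 | OCC1=C[C@@H](O)[C@H]2O[C@](C)(OC)[C@@](C)(OC)O[C@@H]2C1
F2 | step 2 | 1,2-epoxide of F1, oxirane cis to O3–H | OC[C@]12O[C@H]1[C@@H](O)[C@H]3O[C@](C)(OC)[C@@](C)(OC)O[C@@H]3C2
F3 | step 2 | 1-(hydroxymethyl)-4,5-O-BDA-cyclohexane-1,3,4,5-tetrol, the C7 alcohol of 6 | OC[C@]1(O)C[C@@H](O)[C@H]2O[C@](C)(OC)[C@@](C)(OC)O[C@@H]2C1
F4 | step 2 | 4,5-O-BDA-quinic acid | OC(=O)[C@]1(O)C[C@@H](O)[C@H]2O[C@](C)(OC)[C@@](C)(OC)O[C@@H]2C1
F5 | step 3 | methyl 2-(phenylselanyl)-4,5-O-BDA-quinate, selenium on C2 trans to O1 | COC(=O)[C@]1(O)[C@H]([Se]c3ccccc3)[C@@H](O)[C@H]2O[C@](C)(OC)[C@@](C)(OC)O[C@@H]2C1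
F6 | step 8 | 3-O-(tert-butyldimethylsilyl)quinide | O[C@@]12C[C@@H](O[Si](C)(C)C(C)(C)C)[C@@H](O)[C@@H](C1)OC2=O
F7 | step 8 | 3-O-(tert-butyldimethylsilyl)-4-O-(4-O-acetyl-p-coumaroyl)quinide | O[C@@]12C[C@@H](O[Si](C)(C)C(C)(C)C)[C@@H](OC(=O)/C=C/c3ccc(OC(C)=O)cc3)[C@@H](C1)OC2=O
F8 | step 8 | 4-O-(4-O-acetyl-p-coumaroyl)quinide | O[C@@]12C[C@@H](O)[C@@H](OC(=O)/C=C/c3ccc(OC(C)=O)cc3)[C@@H](C1)OC2=O
F9 | step 12 | 3-O-caffeoyl-4-O-p-coumaroylquinide | O[C@@]12C[C@@H](OC(=O)/C=C/c3ccc(O)c(O)c3)[C@@H](OC(=O)/C=C/c3ccc(O)cc3)[C@@H](C1)OC2=O
A1 | alternative 1 | (1-formylcyclohex-3-en-1-yl) benzoate | O=C[C@]1(OC(=O)c2ccccc2)CCC=CC1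
A2 | alternative 1 | buta-1,3-diene | C=CC=C
A3 | alternative 1 | 2-(benzoyloxy)acrolein | C=C(C=O)OC(=O)c1ccccc1
A4 | alternative 2 | methyl 5-(tert-butyldimethylsilyloxy)-2,3-dioxabicyclo[2.2.2]oct-7-ene-1-carboxylate | COC(=O)[C@@]12C=C[C@@H](OO1)[C@H](O[Si](C)(C)C(C)(C)C)C2
A5 | alternative 2 | methyl 5-(tert-butyldimethylsilyloxy)cyclohexa-1,3-diene-1-carboxylate | COC(=O)C1=CC=C[C@H](O[Si](C)(C)C(C)(C)C)C1
A6 | alternative 3 | 4-hydroxy-5-oxo-4-(2-oxoethyl)oxolane-2-carbaldehyde (lactone dialdehyde) | O=CC[C@]1(O)C[C@H](C=O)OC1=O
A7 | alternative 3 | quinide (identical with 8) | O[C@@]12C[C@@H](O)[C@@H](O)[C@@H](C1)OC2=O
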